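**Plan**

1. Retrosynthetic cuts, in order: the C6–prenyl bond and the lactone C–O bond; the C8–CH(Ph) and O7–acyl bonds (annulation with cinnamaldehyde); the C5–C6 bond of the carbocycle; then O1–C2, C4–C4a and C6–CH2(cyclobutyl). This leaves triacetic acid lactone, tiglic acid, cinnamaldehyde, prenol and verbenone.
2. Enabling feature: ring C4a–C5–C6–C7–C8–C8a is a 1,3,5-trioxygenated carbocycle with carbonyl C5 between C4a and C6. It is the C-acyl isomer of a 2-pyranone whose ring oxygen bridges C5 and C7. That pyranone has one OH (future O1) and one nucleophilic carbon (future C4a), so the chromanone regiochemistry is fixed before the carbocycle exists.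
3. Forward order: verbenone to the cyclobutylmethyl iodide; alkylation of the lactone dianion; C-tigloylation; oxa-Michael closure of the dihydropyranone ring; anionic pyranone-to-benzene isomerisation that closes the carbocycle at C5–C6; a lactone on C8/O7 as a temporary ring; dearomatising prenylation at C6; lactone opening.
4. Stereochemistry: cyclobutane centres from (1S,5S)-verbenone (chiral pool); cis C2/C3 from quinine-catalysed oxa-Michael addition with kinetic protonation; the benzylic centre from a chiral carbene catalyst; C6 from a chiral palladium catalyst.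

Key step: step 8

Remark: atom labels are the chromanone numbers of the core (O1, C2, C3, C4, C4a, C5 to C8, C8a); descriptors of 19 refer to the drawn enol tautomer; the sense of induction in steps 7, 9 and 11 is assigned by analogy, and the enantiomeric catalyst would be used in the same step if it proves opposite.

**Route**

Step 1
Reactants: 1 (1S,5S)-verbenone
Product: 2 (1S,3R)-3-acetyl-2,2-dimethylcyclobutane-1-carboxylic acid (cis-pinononic acid)
Conditions: RuCl3·xH2O (2 mol%), NaIO4 (4.1 equiv), MeCN/EtOAc/H2O, rt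
Reagents that add atoms: sodium periodate, [Na+].[O-]I(=O)(=O)=O; water, O
Why: Oxidative alkene cleavage by catalytically generated ruthenium tetroxide opens the enone C=C, the α-keto acid loses CO2 oxidatively, and both ring stereocentres and their cis relationship are carried over unchanged from the bicycle.

Step 2
Reactants: 2 (1S,3R)-3-acetyl-2,2-dimethylcyclobutane-1-carboxylic acid
Product: 3 (1S,3S)-2,2-dimethyl-3-(prop-1-en-2-yl)cyclobutane-1-carboxylic acid
Conditions: Ph3PCH3Br (2.5 equiv), KOtBu (3.4 equiv), THF, 0 °C to rt; aq. citric acid work-up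
Reagents that add atoms: methyltriphenylphosphonium bromide, C[P+](c1ccccc1)(c1ccccc1)c1ccccc1.[Br-]
Why: Wittig methylenation of the methyl ketone on its carboxylate salt; enolisation toward the ring carbon would need a strained exocyclic cyclobutylidene enolate, so the cis C3 centre should survive.

Step 3
Reactants: 3 (1S,3S)-2,2-dimethyl-3-(prop-1-en-2-yl)cyclobutane-1-carboxylic acid
Product: 4 [(1S,3S)-2,2-dimethyl-3-(prop-1-en-2-yl)cyclobutyl]methanol
Conditions: LiAlH4, THF, 0 °C to rt; aq. NaOH work-up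
Reagents that add atoms: none
Why: Hydride reduction of the carboxylic acid to the primary alcohol leaves the 1,1-disubstituted alkene and the ring stereocentres untouched.

Step 4
Reactants: 4 [(1S,3S)-2,2-dimethyl-3-(prop-1-en-2-yl)cyclobutyl]methanol
Product: 5 (1S,3S)-1-(iodomethyl)-2,2-dimethyl-3-(prop-1-en-2-yl)cyclobutane
Conditions: I2, PPh3, imidazole, CH2Cl2, 0 °C to rt
Reagents that add atoms: iodine, II
Why: Appel-type iodination proceeds by SN2 displacement at the exocyclic CH2, so no ring stereocentre is involved and no cyclobutylcarbinyl cation (ring expansion) is formed.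

Step 5
Reactants: 6 4-hydroxy-6-methyl-2H-pyran-2-one (triacetic acid lactone); 5 (1S,3S)-1-(iodomethyl)-2,2-dimethyl-3-(prop-1-en-2-yl)cyclobutane
Product: 7 6-{2-[(1S,3S)-2,2-dimethyl-3-(prop-1-en-2-yl)cyclobutyl]ethyl}-4-hydroxy-2H-pyran-2-one
Conditions: LiN(i-Pr)2 (2.3 equiv), THF/DMPU, −78 °C; then 5, −78 to 0 °C; aq. NH4Cl
Reagents that add atoms: none
Why: Dianion alkylation: the O,C-dilithio derivative of 6 reacts at its terminal carbanion (the 6-methyl carbon, future C6) with the primary iodide by SN2, joining the cyclobutane to the triketide lactone.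

Step 6
Reactants: 7 6-{2-[(1S,3S)-2,2-dimethyl-3-(prop-1-en-2-yl)cyclobutyl]ethyl}-4-hydroxy-2H-pyran-2-one; 8 tiglic acid [(2E)-2-methylbut-2-enoic acid]
Product: 10 6-{2-[(1S,3S)-2,2-dimethyl-3-(prop-1-en-2-yl)cyclobutyl]ethyl}-4-hydroxy-3-[(2E)-2-methylbut-2-enoyl]-2H-pyran-2-one, via O-tigloyl pyranone ester 9 (not isolated)
Conditions: N,N'-dicyclohexylcarbodiimide (DCC), 4-(dimethylamino)pyridine (DMAP, 1.2 equiv), CH2Cl2, 0 °C to rt, then 40 °C
Reagents that add atoms: none
Why: Steglich esterification of the 4-hydroxyl followed by DMAP-mediated 1,3 O-to-C acyl shift (Fries-type rearrangement of the enol ester) puts the acyl group on C3 of the pyranone, its only nucleophilic carbon and the future C4a; the α,β-dimethyl enone is a poor Michael acceptor, so the (E)-tigloyl unit should survive.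

Step 7
Reactants: 10 6-{2-[(1S,3S)-2,2-dimethyl-3-(prop-1-en-2-yl)cyclobutyl]ethyl}-4-hydroxy-3-[(2E)-2-methylbut-2-enoyl]-2H-pyran-2-one
Product: 11 (2R,3S)-7-{2-[(1S,3S)-2,2-dimethyl-3-(prop-1-en-2-yl)cyclobutyl]ethyl}-2,3-dimethyl-2,3-dihydro-4H,5H-pyrano[4,3-b]pyran-4,5-dione
Conditions: (−)-quinine (15 mol%), chlorobenzene, 0 °C to rt
Reagents that add atoms: none
Why: Amine-catalysed 6-endo-trig intramolecular oxa-Michael addition of the only hydroxyl (so O1 can only end on C8a); the quininium ion pair selects the face of the enone β-carbon (C2 = R, by analogy with o-tigloyl phenols) and the enol is protonated anti to the new C2 methyl, giving the kinetic cis (2R,3S) ring, with the cyclobutane centres too remote to interfere.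

Step 8
Reactants: 11 (2R,3S)-7-{2-[(1S,3S)-2,2-dimethyl-3-(prop-1-en-2-yl)cyclobutyl]ethyl}-2,3-dimethyl-2,3-dihydro-4H,5H-pyrano[4,3-b]pyran-4,5-dione
Product: 13 (2R,3S)-6-{[(1R,3S)-2,2-dimethyl-3-(prop-1-en-2-yl)cyclobutyl]methyl}-5,7-dihydroxy-2,3-dimethyl-2,3-dihydro-4H-chromen-4-one, via acylketene lithium enolate 12 (not isolated)
Conditions: LiN(SiMe3)2 (2.2 equiv, the product being diprotic), THF, −78 °C to 0 °C; aq. NH4Cl
Reagents that add atoms: none
Why: Proposed new method: the amide base removes a proton from the side-chain CH2 on C7 (vinylogous to both the C5 lactone and the C4 ketone), the dienolate expels the ring oxygen from C5 (E1cB) to give acylketene 12 carrying a 2-oxido-diene, and the enolate carbon (future C6) adds to the ketene carbon C5, after which tautomerisation to the bis-phenoxide makes the process irreversible. The closest known reaction types are the alkoxide-mediated rearrangement of enol lactones to cyclic 1,3-diketones (benzylidenephthalide to 2-phenylindane-1,3-dione, pyranone to phloroglucinol by ring opening and Claisen condensation), ketene formation from ester enolates bearing a good leaving group, and the 6π-electrocyclisation of dienylketenes to phenols. The carbocycle is closed by a thermally allowed disrotatory 6π-electrocyclisation of the C5=C4a–C8a=C8–C7=C6 array, equivalent to a 6-(enolendo)-exo-dig C-acylation; a direct 1,3-shift would need a four-membered transition state, which is why fragmentation to the ketene is required. No new stereocentre is formed (C6 becomes aromatic), and C2/C3 should be retained because the C4 carbonyl is part of the delocalised anion throughout, so C3–H is not acidic and retro-oxa-Michael opening is not available. The selectivity needed is C- over O-closure of the ketene: O-closure only regenerates the lactone anion, whereas C-closure is drained by aromatisation; C4a and C7 are held cis on the C8a=C8 bond by the former ring. Because O1 is already bonded to C8a, the 5,7-dihydroxy-6-alkyl pattern of 13 is unambiguous.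

Step 9
Reactants: 13 (2R,3S)-6-{[(1R,3S)-2,2-dimethyl-3-(prop-1-en-2-yl)cyclobutyl]methyl}-5,7-dihydroxy-2,3-dimethyl-2,3-dihydro-4H-chromen-4-one; 14 (E)-cinnamaldehyde
Product: 15 (2R,3S,10S)-6-{[(1R,3S)-2,2-dimethyl-3-(prop-1-en-2-yl)cyclobutyl]methyl}-5-hydroxy-2,3-dimethyl-10-phenyl-2,3,9,10-tetrahydro-4H,8H-pyrano[2,3-f]chromene-4,8-dione
Conditions: (5aS,10bR)-2-mesityl-5a,10b-dihydro-4H,6H-indeno[2,1-b][1,2,4]triazolo[4,3-d][1,4]oxazin-2-ium tetrafluoroborate (10 mol%), i-Pr2NEt (20 mol%), 3,3',5,5'-tetra-tert-butyl-4,4'-diphenoquinone (1.1 equiv), 4 Å molecular sieves, toluene/THF, rt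
Reagents that add atoms: none
Why: Oxidative carbene catalysis turns 14 into an α,β-unsaturated acyl azolium, to which C8 of the vinylogous acid 13 (the only free ring carbon) adds in conjugate fashion (or by O-acylation and Coates–Claisen shift); O7, the only free ortho oxygen, then captures the acyl group to close the lactone, and the aminoindanol backbone shields one face of the β-carbon so that the benzylic centre should be S.

Step 10
Reactants: 16 3-methylbut-2-en-1-ol (prenol)
Product: 17 tert-butyl 3-methylbut-2-en-1-yl carbonate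
Conditions: di-tert-butyl dicarbonate, 4-(dimethylamino)pyridine (5 mol%), CH2Cl2, rt
Reagents that add atoms: di-tert-butyl dicarbonate, CC(C)(C)OC(=O)OC(=O)OC(C)(C)C
Why: DMAP-catalysed tert-butoxycarbonylation of the primary allylic alcohol gives a carbonate that ionises to a π-prenyl complex and its own base without further additives.

Step 11
Reactants: 15 (2R,3S,10S)-6-{[(1R,3S)-2,2-dimethyl-3-(prop-1-en-2-yl)cyclobutyl]methyl}-5-hydroxy-2,3-dimethyl-10-phenyl-2,3,9,10-tetrahydro-4H,8H-pyrano[2,3-f]chromene-4,8-dione; 17 tert-butyl 3-methylbut-2-en-1-yl carbonate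
Product: 18 (2R,3S,6R,10S)-6-{[(1R,3S)-2,2-dimethyl-3-(prop-1-en-2-yl)cyclobutyl]methyl}-2,3-dimethyl-6-(3-methylbut-2-en-1-yl)-10-phenyl-2,3,9,10-tetrahydro-4H,8H-pyrano[2,3-f]chromene-4,5,8(6H)-trione
Conditions: tris(dibenzylideneacetone)dipalladium chloroform adduct, Pd2(dba)3·CHCl3 (2.5 mol%), N,N'-[(1R,2R)-cyclohexane-1,2-diyl]bis[2-(diphenylphosphanyl)benzamide] (7.5 mol%), 17 (1.5 equiv), 1,4-dioxane, rt
Reagents that add atoms: none
Why: Tsuji–Trost asymmetric allylic dearomatisation: zerovalent palladium ionises 17 to the π-prenyl cation and tert-butoxide, which deprotonates the C5 phenol; the phenoxide is alkylated at C6 (ortho to O5, para to O1, with C8 blocked and any O-prenyl ether re-ionising) at the unsubstituted prenyl terminus, and the C2-symmetric ligand pocket should select the C6 face (6R) because the resident centres are remote.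

Step 12
Reactants: 18 (2R,3S,6R,10S)-6-{[(1R,3S)-2,2-dimethyl-3-(prop-1-en-2-yl)cyclobutyl]methyl}-2,3-dimethyl-6-(3-methylbut-2-en-1-yl)-10-phenyl-2,3,9,10-tetrahydro-4H,8H-pyrano[2,3-f]chromene-4,5,8(6H)-trione
Product: 19 (3S)-3-[(2R,3S,6R)-6-{[(1R,3S)-2,2-dimethyl-3-(prop-1-en-2-yl)cyclobutyl]methyl}-4-hydroxy-2,3-dimethyl-6-(3-methylbut-2-en-1-yl)-5,7-dioxo-3,5,6,7-tetrahydro-2H-chromen-8-yl]-3-phenylpropanoic acid (CNP0328119.1)
Conditions: LiOH (3 equiv), THF/H2O, 0 °C; then 0.5 M aq. HCl to pH 3, 0 °C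
Reagents that add atoms: lithium hydroxide, [Li+].[OH-]
Why: Saponification of the enol lactone (a vinylogous anhydride) at the lactone carbonyl releases the carboxylate and the C7 enolate; under base the β-triketone is a delocalised anion, so C3–H is not acidic and the cis-dimethyl unit, C6 and the benzylic centre should be retained on acidification.

**Compound list**

1 | (1S,5S)-verbenone [(1S,5S)-4,6,6-trimethylbicyclo[3.1.1]hept-3-en-2-one] | CC1=CC(=O)[C@H]2C[C@@H]1C2(C)C | starting material
2 | (1S,3R)-3-acetyl-2,2-dimethylcyclobutane-1-carboxylic acid | CC(=O)[C@@H]1C[C@H](C(=O)O)C1(C)C | intermediate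
3 | (1S,3S)-2,2-dimethyl-3-(prop-1-en-2-yl)cyclobutane-1-carboxylic acid | C=C(C)[C@@H]1C[C@H](C(=O)O)C1(C)C | intermediate
4 | [(1S,3S)-2,2-dimethyl-3-(prop-1-en-2-yl)cyclobutyl]methanol | C=C(C)[C@@H]1C[C@H](CO)C1(C)C | intermediate
5 | (1S,3S)-1-(iodomethyl)-2,2-dimethyl-3-(prop-1-en-2-yl)cyclobutane | C=C(C)[C@@H]1C[C@H](CI)C1(C)C | intermediate
6 | 4-hydroxy-6-methyl-2H-pyran-2-one (triacetic acid lactone) | CC1=CC(O)=CC(=O)O1 | starting material
7 | 6-{2-[(1S,3S)-2,2-dimethyl-3-(prop-1-en-2-yl)cyclobutyl]ethyl}-4-hydroxy-2H-pyran-2-one | C=C(C)[C@@H]1C[C@H](CCC2=CC(O)=CC(=O)O2)C1(C)C | intermediate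
8 | tiglic acid [(2E)-2-methylbut-2-enoic acid] | C/C=C(\C)C(=O)O | starting material
9 | 6-{2-[(1S,3S)-2,2-dimethyl-3-(prop-1-en-2-yl)cyclobutyl]ethyl}-2-oxo-2H-pyran-4-yl (2E)-2-methylbut-2-enoate | C=C(C)[C@@H]1C[C@H](CCC2=CC(OC(=O)/C(C)=C/C)=CC(=O)O2)C1(C)C | intermediate
10 | 6-{2-[(1S,3S)-2,2-dimethyl-3-(prop-1-en-2-yl)cyclobutyl]ethyl}-4-hydroxy-3-[(2E)-2-methylbut-2-enoyl]-2H-pyran-2-one | C=C(C)[C@@H]1C[C@H](CCC2=CC(O)=C(C(=O)O2)C(=O)/C(C)=C/C)C1(C)C | intermediate
11 | (2R,3S)-7-{2-[(1S,3S)-2,2-dimethyl-3-(prop-1-en-2-yl)cyclobutyl]ethyl}-2,3-dimethyl-2,3-dihydro-4H,5H-pyrano[4,3-b]pyran-4,5-dione | C=C(C)[C@@H]1C[C@H](CCC2=CC3=C(C(=O)O2)C(=O)[C@@H](C)[C@@H](C)O3)C1(C)C | intermediate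
12 | acylketene lithium enolate: (2R,3S)-2,3-dimethyl-4-oxo-5-(oxomethylidene)dihydropyran-6-ylidene unit carrying the lithium 2-oxidobut-2-enylidene chain to the cyclobutane | C=C(C)[C@@H]1C[C@H](CC=C([O-])/C=C2/O[C@H](C)[C@H](C)C(=O)C2=C=O)C1(C)C.[Li+] | intermediate
13 | (2R,3S)-6-{[(1R,3S)-2,2-dimethyl-3-(prop-1-en-2-yl)cyclobutyl]methyl}-5,7-dihydroxy-2,3-dimethyl-2,3-dihydro-4H-chromen-4-one | C=C(C)[C@@H]1C[C@H](Cc2c(O)cc3c(c2O)C(=O)[C@@H](C)[C@@H](C)O3)C1(C)C | intermediate
14 | (E)-cinnamaldehyde | O=C/C=C/c1ccccc1 | starting material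
15 | (2R,3S,10S)-6-{[(1R,3S)-2,2-dimethyl-3-(prop-1-en-2-yl)cyclobutyl]methyl}-5-hydroxy-2,3-dimethyl-10-phenyl-2,3,9,10-tetrahydro-4H,8H-pyrano[2,3-f]chromene-4,8-dione | C=C(C)[C@@H]1C[C@H](Cc2c(O)c3C(=O)[C@@H](C)[C@@H](C)Oc3c3[C@H](c4ccccc4)CC(=O)Oc23)C1(C)C | intermediate
16 | 3-methylbut-2-en-1-ol (prenol) | CC(C)=CCO | starting material
17 | tert-butyl 3-methylbut-2-en-1-yl carbonate | CC(C)=CCOC(=O)OC(C)(C)C | intermediate
18 | (2R,3S,6R,10S)-6-{[(1R,3S)-2,2-dimethyl-3-(prop-1-en-2-yl)cyclobutyl]methyl}-2,3-dimethyl-6-(3-methylbut-2-en-1-yl)-10-phenyl-2,3,9,10-tetrahydro-4H,8H-pyrano[2,3-f]chromene-4,5,8(6H)-trione | C=C(C)[C@@H]1C[C@H](C[C@@]2(CC=C(C)C)C(=O)C3=C(O[C@H](C)[C@H](C)C3=O)C4=C2OC(=O)C[C@H]4c5ccccc5)C1(C)C | intermediate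
19 | (3S)-3-[(2R,3S,6R)-6-{[(1R,3S)-2,2-dimethyl-3-(prop-1-en-2-yl)cyclobutyl]methyl}-4-hydroxy-2,3-dimethyl-6-(3-methylbut-2-en-1-yl)-5,7-dioxo-3,5,6,7-tetrahydro-2H-chromen-8-yl]-3-phenylpropanoic acid | C=C(C)[C@@H]1C[C@H](C[C@@]2(CC=C(C)C)C(=O)C3=C(O)[C@@H](C)[C@@H](C)OC3=C([C@@H](CC(=O)O)c3ccccc3)C2=O)C1(C)C | target

**Summary**

Total step count: 12. Longest linear sequence: 11 steps (steps 1 to 9, 11 and 12, from 1); step 10 is a one-step side branch.

**Steps most likely to fail**

Step 8 (carries the new-method label). The lithiated pyranone may not fragment to the acylketene, the ketene may re-close only at oxygen or be consumed by a second anion (oligomerisation), or excess base may erode the cis C3 centre by enolisation. The fallback replaces the one-flask fragmentation by the classical two-stage sequence of external alkoxide ring opening and Dieckmann condensation. It sets out from 11: NaOMe (1.05 equiv) in MeOH at 0 °C should open the activated lactone at C5 to methyl (2R,3S)-6-{4-[(1S,3S)-2,2-dimethyl-3-(prop-1-en-2-yl)cyclobutyl]-2-oxobutyl}-2,3-dimethyl-4-oxo-3,4-dihydro-2H-pyran-5-carboxylate F1. KOtBu in THF at −20 °C should then close the ketone enolate carbon onto the ester (the 5-oxo ester to cyclohexane-1,3-dione Claisen cyclisation), and aromatisation returns the route at 13.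

Step 11. Facial selectivity at C6 may be poor, since the two faces differ only through remote groups, and O-prenylation of the single chelated phenoxide may not funnel to carbon. The fallback uses an ion-pairing chiral cation on the doubly ionised acylphloroglucinol instead of palladium chemistry on the lactone. It sets out from 15: NaOMe in MeOH at 0 °C should open the lactone to methyl (3S)-3-[(2R,3S)-6-{[(1R,3S)-2,2-dimethyl-3-(prop-1-en-2-yl)cyclobutyl]methyl}-5,7-dihydroxy-2,3-dimethyl-4-oxo-3,4-dihydro-2H-chromen-8-yl]-3-phenylpropanoate F2. Alkylative dearomatisation with prenyl bromide under solid–liquid phase transfer (CsOH·H2O, O-allyl-N-(9-anthracenylmethyl)cinchonidinium bromide, toluene/CHCl3, −40 °C) should then place the prenyl group on C6, which is now flanked by two oxido groups, giving methyl (3S)-3-[(2R,3S,6R)-6-{[(1R,3S)-2,2-dimethyl-3-(prop-1-en-2-yl)cyclobutyl]methyl}-4-hydroxy-2,3-dimethyl-6-(3-methylbut-2-en-1-yl)-5,7-dioxo-3,5,6,7-tetrahydro-2H-chromen-8-yl]-3-phenylpropanoate F3; any C6 epimer would be removed by chromatography. LiOH in THF/H2O at 0 °C then returns the route at 19.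

Step 9. The acyl-deactivated phenol may add too slowly to the unsaturated acyl azolium, the acyl group may be diverted to O5 or O7 as a simple ester, or enantiofacial control may be low. The fallback uses a more electrophilic acceptor under hydrogen-bonding bifunctional catalysis. It sets out from 13: conjugate (Friedel–Crafts-type) addition of C8 to 5-benzylidene-2,2-dimethyl-1,3-dioxane-4,6-dione with the quinine- or quinidine-derived 9-epi squaramide 3-{[3,5-bis(trifluoromethyl)phenyl]amino}-4-[(6'-methoxycinchonan-9-yl)amino]cyclobut-3-ene-1,2-dione (10 mol%, the pseudoenantiomer found in a two-run screen to set the S benzylic centre) in CH2Cl2 at −20 °C should give 5-[(S)-{(2R,3S)-6-{[(1R,3S)-2,2-dimethyl-3-(prop-1-en-2-yl)cyclobutyl]methyl}-5,7-dihydroxy-2,3-dimethyl-4-oxo-3,4-dihydro-2H-chromen-8-yl}(phenyl)methyl]-2,2-dimethyl-1,3-dioxane-4,6-dione F4. Warming in toluene at 90 °C should then let O7 open the dioxanedione with loss of acetone and carbon dioxide, returning the route at 15.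

Further compounds
F1 | step 8 | methyl (2R,3S)-6-{4-[(1S,3S)-2,2-dimethyl-3-(prop-1-en-2-yl)cyclobutyl]-2-oxobutyl}-2,3-dimethyl-4-oxo-3,4-dihydro-2H-pyran-5-carboxylate | C=C(C)[C@@H]1C[C@H](CCC(=O)CC2=C(C(=O)OC)C(=O)[C@@H](C)[C@@H](C)O2)C1(C)C
F2 | step 11 | methyl (3S)-3-[(2R,3S)-6-{[(1R,3S)-2,2-dimethyl-3-(prop-1-en-2-yl)cyclobutyl]methyl}-5,7-dihydroxy-2,3-dimethyl-4-oxo-3,4-dihydro-2H-chromen-8-yl]-3-phenylpropanoate | C=C(C)[C@@H]1C[C@H](Cc2c(O)c3C(=O)[C@@H](C)[C@@H](C)Oc3c([C@@H](CC(=O)OC)c3ccccc3)c2O)C1(C)C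
F3 | step 11 | methyl (3S)-3-[(2R,3S,6R)-6-{[(1R,3S)-2,2-dimethyl-3-(prop-1-en-2-yl)cyclobutyl]methyl}-4-hydroxy-2,3-dimethyl-6-(3-methylbut-2-en-1-yl)-5,7-dioxo-3,5,6,7-tetrahydro-2H-chromen-8-yl]-3-phenylpropanoate | C=C(C)[C@@H]1C[C@H](C[C@@]2(CC=C(C)C)C(=O)C3=C(O)[C@@H](C)[C@@H](C)OC3=C([C@@H](CC(=O)OC)c3ccccc3)C2=O)C1(C)C
F4 | step 9 | 5-[(S)-{(2R,3S)-6-{[(1R,3S)-2,2-dimethyl-3-(prop-1-en-2-yl)cyclobutyl]methyl}-5,7-dihydroxy-2,3-dimethyl-4-oxo-3,4-dihydro-2H-chromen-8-yl}(phenyl)methyl]-2,2-dimethyl-1,3-dioxane-4,6-dione | C=C(C)[C@@H]1C[C@H](Cc2c(O)c3C(=O)[C@@H](C)[C@@H](C)Oc3c([C@@H](C3C(=O)OC(C)(C)OC3=O)c3ccccc3)c2O)C1(C)C
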